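**Retrosynthetic overview**
1. Target 29 comes from the C1 aldehyde 20 and the 2-lithiated arene 26 (addition, oxidation, MOM removal); the electron-rich arene is brought in only after the oxidative step.
2. Aldehyde 20 comes from keto ester 15: the C3 ketone becomes the C3-methyl C3=C4 alkene (C4 enol triflate, iron-catalysed methylation) and the ester becomes the aldehyde.
3. Feature used: in the cyclohexene ring, C1 (acyl-bearing) and C2 (prenyl-bearing) are both alpha to a carbonyl group once C3 is carried as a ketone, so C1–C2 is the central bond of a 1,4-dicarbonyl unit. It is made by anodic coupling of a ketene silyl acetal (C1) with a silyl enol ether (C2) in 13.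
4. Precursor 13 comes from vinyl ketone 8 (regiospecific enol ether by conjugate addition), which comes from enoate 5 (Rh/(R)-BINAP phenyl addition sets C6), made from pent-4-enoic acid 1 and methyl acrylate 4 by cross-metathesis.
5. Ring order: the cyclohexane ring is the only ring formed (step 7; both benzene rings are bought), and C1 and C2 are set by base equilibration against C6 right after closure.

Key step: step 7

Assumption on numbering: the ring atoms are C1 (acyl-bearing), C2 (prenyl), C3 (methyl), C4, C5, C6 (phenyl); the target is the (1S,2S,6S) isomer, with the acyl group trans to both neighbours.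
Remark on the arene: both phenols ortho to the ketone are carried as MOM ethers, starting from commercial 3-hydroxy-4,5-dimethoxybenzaldehyde, so that no Lewis-acid demethylation is needed next to the acid-sensitive alkenes.
Remark on silyl groups: the ketene acetal carries tert-butyldimethylsilyl and the ketone enol ether trimethylsilyl.

**Route**

Step 1
Reactants: 1 pent-4-enoic acid
Product: 3 N-methoxy-N-methylpent-4-enamide, via 1-(imidazol-1-yl)pent-4-en-1-one 2 (not isolated)
Conditions: CDI, CH2Cl2, rt; then MeNH(OMe)·HCl, rt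
Reagents that add atoms: N,O-dimethylhydroxylamine hydrochloride, CNOC.Cl
Why: Activation of the acid as its acyl imidazolide followed by aminolysis (Weinreb amide formation) is a clean amide coupling, and no stereocentre is involved.

Step 2
Reactants: 3 N-methoxy-N-methylpent-4-enamide; 4 methyl acrylate (3 equiv)
Product: 5 methyl (2E)-6-[methoxy(methyl)amino]-6-oxohex-2-enoate
Conditions: second-generation Grubbs catalyst (3 mol%), CH2Cl2, 40 °C
Reagents that add atoms: none
Why: Olefin cross-metathesis of a terminal alkene with an excess of the electron-poor acrylate should give the (E)-enoate selectively, because the acrylate homodimerises slowly and the E cross product is the thermodynamic outcome.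

Step 3
Reactants: 5 methyl (2E)-6-[methoxy(methyl)amino]-6-oxohex-2-enoate; 6 phenylboronic acid (2.5 equiv)
Product: 7 methyl (3S)-6-[methoxy(methyl)amino]-6-oxo-3-phenylhexanoate
Conditions: Rh(acac)(C2H4)2 (3 mol%), (R)-BINAP, dioxane–H2O (10:1), 100 °C
Reagents that add atoms: none
Why: Hayashi–Miyaura asymmetric 1,4-addition, in which the phenylrhodium–(R)-BINAP species inserts the (E)-enoate on the enantioface that leads to the 3S benzylic centre (the facial preference that gives (R)-3-phenylcyclohexanone from cyclohexenone with the same ligand), while the Weinreb amide is inert to the catalyst.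

Step 4
Reactants: 7 methyl (3S)-6-[methoxy(methyl)amino]-6-oxo-3-phenylhexanoate
Product: 8 methyl (3S)-6-oxo-3-phenyloct-7-enoate
Conditions: CH2=CHMgBr (1.3 equiv), THF, −78 → −10 °C; poured into cold 1 M HCl
Reagents that add atoms: vinylmagnesium bromide, C=C[Mg]Br
Why: Weinreb ketone synthesis, in which the chelated tetrahedral magnesium adduct blocks over-addition and the amide is attacked faster than the methyl ester at low temperature; the acidic quench keeps the released amine from adding to the vinyl ketone, and C3 is not touched.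

Step 5
Reactants: 8 methyl (3S)-6-oxo-3-phenyloct-7-enoate; 9 1-bromo-2-methylprop-1-ene
Product: 11 methyl (3S,6Z)-10-methyl-3-phenyl-6-[(trimethylsilyl)oxy]undeca-6,9-dienoate, via (2-methylprop-1-en-1-yl)magnesium bromide 10 (not isolated)
Conditions: 9, Mg, THF, reflux; then CuBr·SMe2 (5 mol%), Me3SiCl, HMPA, 8, THF, −78 °C; Et3N, cold aq NaHCO3
Reagents that add atoms: chlorotrimethylsilane, C[Si](C)(C)Cl
Why: Me3SiCl-accelerated copper-catalysed conjugate addition of the alkenyl Grignard reagent to the vinyl ketone, with silylation of the enolate as it forms, should give the enol ether regiospecifically toward C7 and mainly as the Z isomer from the s-cis enone, the ester being untouched at −78 °C.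

Step 6
Reactants: 11 methyl (3S,6Z)-10-methyl-3-phenyl-6-[(trimethylsilyl)oxy]undeca-6,9-dienoate
Product: 13 tert-butyl{[(3S,6Z)-1-methoxy-10-methyl-3-phenyl-6-[(trimethylsilyl)oxy]undeca-1,6,9-trien-1-yl]oxy}dimethylsilane (C1=C2 geometry as formed), via lithium ester enolate 12 (not isolated)
Conditions: LiN(i-Pr)2, THF, −78 °C; then t-BuMe2SiCl, DMPU, −78 → 0 °C; pentane, cold aq NaHCO3; used crude
Reagents that add atoms: tert-butyldimethylsilyl chloride, CC(C)(C)[Si](C)(C)Cl
Why: Kinetic enolisation of the ester with the lithium amide and O-silylation (Ireland-type ketene silyl acetal formation) is expected because the silyl enol ether has no comparably acidic hydrogen, and the more robust tert-butyldimethylsilyl group is chosen so that the ketene acetal survives the methanolic electrolyte of step 7; C3 is not affected.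

Step 7
Reactants: 13 tert-butyl{[(3S,6Z)-1-methoxy-10-methyl-3-phenyl-6-[(trimethylsilyl)oxy]undeca-1,6,9-trien-1-yl]oxy}dimethylsilane
Product: 15 methyl (1R,2S,6S)-2-(3-methylbut-2-en-1-yl)-3-oxo-6-phenylcyclohexane-1-carboxylate, via C1/C2 epimer mixture of this keto ester 14 (not isolated)
Conditions: reticulated vitreous carbon anode, Pt cathode, undivided cell, constant current (about 2.2 F/mol), LiClO4 (0.1 M), 2,6-lutidine, MeOH–CH2Cl2 (1:4), 0.02 M, 0 °C; aqueous work-up; then NaOMe, MeOH, rt
Reagents that add atoms: none
Why: Proposed new method: anodic one-electron oxidation takes place at the ketene silyl acetal, the most electron-rich pi system present, and the radical cation is attacked at its carbon C1 by the nucleophilic beta-carbon C2 of the silyl enol ether; a second electron transfer and transfer of both silyl groups to methanol leave the ester and the C3 ketone, that is the 1,4-dicarbonyl unit. The closest known reaction types are the intramolecular anodic coupling of enol ether radical cations with enol ether and silyl enol ether nucleophiles in this same electrolyte, and the oxidative cyclisation of silyl bis-enol ethers and bis-enolates to 1,4-dicarbonyl compounds by tetravalent cerium or divalent copper oxidants; an anodic ketene silyl acetal–silyl enol ether pair closing a ring in this way is the untested element. The cyclohexanone ring closes 6-exo with respect to the ketene acetal C=C and 6-endo with respect to the enol ether C=C, the five-membered alternative being disfavoured because it would require attack through the oxygen-bearing, non-nucleophilic enol carbon. The new centres C1 and C2 are not controlled in the bond-forming event, but both are alpha to a carbonyl group, so NaOMe should equilibrate them to the all-equatorial chair dictated by the fixed C6 phenyl group (1,2-trans, 1,6-trans), while C6 is not enolisable and keeps its configuration. The step needs chemoselective oxidation (the ketene acetal is oxidised well before the trisubstituted alkene, and no electron-rich arene is yet present), regiochemistry at C2 (fixed by the regiospecific enol ether from step 5) and ring closure ahead of dimerisation or methanol capture (dilute solution, six-membered transition state).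

Step 8
Reactants: 15 methyl (1R,2S,6S)-2-(3-methylbut-2-en-1-yl)-3-oxo-6-phenylcyclohexane-1-carboxylate
Product: 17 methyl (1R,2S,6S)-2-(3-methylbut-2-en-1-yl)-6-phenyl-3-[(trifluoromethanesulfonyl)oxy]cyclohex-3-ene-1-carboxylate, via potassium C3–C4 enolate 16 (not isolated)
Conditions: KN(SiMe3)2 (1.05 equiv), THF, −78 °C; then 2-[N,N-bis(trifluoromethylsulfonyl)amino]-5-chloropyridine, −78 °C; aq NH4Cl
Reagents that add atoms: 2-[N,N-bis(trifluoromethylsulfonyl)amino]-5-chloropyridine, O=S(=O)(N(c1ccc(Cl)cn1)S(=O)(=O)C(F)(F)F)C(F)(F)F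
Why: Kinetic enolate formation and O-triflation: the hindered amide base should remove a hydrogen from the unhindered C4 methylene in preference to the tertiary C2–H and the less acidic ester alpha-hydrogen at C1, and the pyridyl triflimide traps the enolate at −78 °C before equilibration, so C1 and C2 keep their configuration.

Step 9
Reactants: 17 methyl (1R,2S,6S)-2-(3-methylbut-2-en-1-yl)-6-phenyl-3-[(trifluoromethanesulfonyl)oxy]cyclohex-3-ene-1-carboxylate
Product: 18 methyl (1S,2S,6S)-3-methyl-2-(3-methylbut-2-en-1-yl)-6-phenylcyclohex-3-ene-1-carboxylate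
Conditions: MeMgBr (1.3 equiv), Fe(acac)3 (5 mol%), THF–NMP, −30 °C
Reagents that add atoms: methylmagnesium bromide, C[Mg]Br
Why: Iron-catalysed Kumada-type cross-coupling of an alkenyl triflate with a methyl Grignard reagent is fast at −30 °C, which should spare the hindered ester, and no stereocentre is involved.

Step 10
Reactants: 18 methyl (1S,2S,6S)-3-methyl-2-(3-methylbut-2-en-1-yl)-6-phenylcyclohex-3-ene-1-carboxylate
Product: 19 [(1S,2S,6S)-3-methyl-2-(3-methylbut-2-en-1-yl)-6-phenylcyclohex-3-en-1-yl]methanol
Conditions: i-Bu2AlH (2.5 equiv), CH2Cl2, −78 → 0 °C; aq KNaC4H4O6 (potassium sodium tartrate)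
Reagents that add atoms: none
Why: Hydride reduction of the ester to the primary alcohol by excess i-Bu2AlH under non-basic conditions, which leaves the alkenes and the C1 configuration unchanged.

Step 11
Reactants: 19 [(1S,2S,6S)-3-methyl-2-(3-methylbut-2-en-1-yl)-6-phenylcyclohex-3-en-1-yl]methanol
Product: 20 (1S,2S,6S)-3-methyl-2-(3-methylbut-2-en-1-yl)-6-phenylcyclohex-3-ene-1-carbaldehyde
Conditions: Dess–Martin periodinane, NaHCO3, CH2Cl2, 0 °C → rt
Reagents that add atoms: none
Why: Dess–Martin oxidation gives the aldehyde under buffered, essentially neutral conditions, so the alpha-stereocentre C1 should not epimerise.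

Step 12
Reactants: 21 3-hydroxy-4,5-dimethoxybenzaldehyde
Product: 22 3,4-dimethoxy-5-(methoxymethoxy)benzaldehyde
Conditions: MOMCl, i-Pr2NEt, CH2Cl2, 0 °C → rt
Reagents that add atoms: chloromethyl methyl ether, COCCl
Why: O-Alkylation of the phenol with MOMCl (acetal protection) is selective because the aldehyde is inert to the amine base and the alkylating agent.

Step 13
Reactants: 22 3,4-dimethoxy-5-(methoxymethoxy)benzaldehyde
Product: 24 3,4-dimethoxy-5-(methoxymethoxy)phenol, via 3,4-dimethoxy-5-(methoxymethoxy)phenyl formate 23 (not isolated)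
Conditions: mCPBA, NaHCO3, CH2Cl2, 0 °C → rt; then K2CO3, MeOH, rt
Reagents that add atoms: 3-chloroperoxybenzoic acid, O=C(OO)c1cccc(Cl)c1
Why: Baeyer–Villiger oxidation of the electron-rich benzaldehyde proceeds with aryl migration (the Dakin-type course favoured by the para methoxy group) to the formate, which is cleaved by methanolysis to the phenol while the MOM ether survives the buffered peracid.

Step 14
Reactants: 24 3,4-dimethoxy-5-(methoxymethoxy)phenol
Product: 25 1,2-dimethoxy-3,5-bis(methoxymethoxy)benzene
Conditions: MOMCl, i-Pr2NEt, CH2Cl2, 0 °C → rt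
Reagents that add atoms: chloromethyl methyl ether, COCCl
Why: A second MOM protection gives the resorcinol bis-MOM ether, in which the ring hydrogen between the two acetals is set up for directed metalation.

Step 15
Reactants: 25 1,2-dimethoxy-3,5-bis(methoxymethoxy)benzene (1.5 equiv); 20 (1S,2S,6S)-3-methyl-2-(3-methylbut-2-en-1-yl)-6-phenylcyclohex-3-ene-1-carbaldehyde
Product: 27 [3,4-dimethoxy-2,6-bis(methoxymethoxy)phenyl][(1S,2S,6S)-3-methyl-2-(3-methylbut-2-en-1-yl)-6-phenylcyclohex-3-en-1-yl]methanol (carbinol epimers), via [3,4-dimethoxy-2,6-bis(methoxymethoxy)phenyl]lithium 26 (not isolated)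
Conditions: 25, n-BuLi, THF, 0 °C; then 20, −78 → −20 °C; aq NH4Cl
Reagents that add atoms: none
Why: Directed ortho-metalation should take place between the two chelating MOM ethers in preference to the position flanked by one MOM ether and a methoxy group, and the aryllithium adds to the aldehyde at −78 °C (1,2-addition); the carbinol centre forms without control and is removed in step 16, while C1 is expected to remain as set.

Step 16
Reactants: 27 [3,4-dimethoxy-2,6-bis(methoxymethoxy)phenyl][(1S,2S,6S)-3-methyl-2-(3-methylbut-2-en-1-yl)-6-phenylcyclohex-3-en-1-yl]methanol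
Product: 28 [3,4-dimethoxy-2,6-bis(methoxymethoxy)phenyl][(1S,2S,6S)-3-methyl-2-(3-methylbut-2-en-1-yl)-6-phenylcyclohex-3-en-1-yl]methanone
Conditions: Dess–Martin periodinane, NaHCO3, CH2Cl2, rt
Reagents that add atoms: none
Why: Dess–Martin oxidation converts the hindered benzylic alcohol into the aryl ketone under neutral conditions and erases the uncontrolled carbinol centre.

Step 17
Reactants: 28 [3,4-dimethoxy-2,6-bis(methoxymethoxy)phenyl][(1S,2S,6S)-3-methyl-2-(3-methylbut-2-en-1-yl)-6-phenylcyclohex-3-en-1-yl]methanone
Product: 29 (2,6-dihydroxy-3,4-dimethoxyphenyl)[(1S,2S,6S)-3-methyl-2-(3-methylbut-2-en-1-yl)-6-phenylcyclohex-3-en-1-yl]methanone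
Conditions: 3 M aq HCl, MeOH, rt → 40 °C
Reagents that add atoms: none
Why: Acid-catalysed acetal exchange with methanol removes both MOM groups to give the two phenols hydrogen-bonded to the ketone, under conditions that trisubstituted alkenes should tolerate and with C1 already in its more stable trans,trans arrangement.

**Compound list**
1 | pent-4-enoic acid | C=CCCC(=O)O | starting material
2 | 1-(imidazol-1-yl)pent-4-en-1-one | C=CCCC(=O)n1ccnc1 | intermediate
3 | N-methoxy-N-methylpent-4-enamide | C=CCCC(=O)N(C)OC | intermediate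
4 | methyl acrylate | C=CC(=O)OC | starting material
5 | methyl (2E)-6-[methoxy(methyl)amino]-6-oxohex-2-enoate | COC(=O)/C=C/CCC(=O)N(C)OC | intermediate
6 | phenylboronic acid | OB(O)c1ccccc1 | starting material
7 | methyl (3S)-6-[methoxy(methyl)amino]-6-oxo-3-phenylhexanoate | COC(=O)C[C@@H](c1ccccc1)CCC(=O)N(C)OC | intermediate
8 | methyl (3S)-6-oxo-3-phenyloct-7-enoate | COC(=O)C[C@@H](c1ccccc1)CCC(=O)C=C | intermediate
9 | 1-bromo-2-methylprop-1-ene | CC(C)=CBr | starting material
10 | (2-methylprop-1-en-1-yl)magnesium bromide | CC(C)=C[Mg]Br | intermediate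
11 | methyl (3S,6Z)-10-methyl-3-phenyl-6-[(trimethylsilyl)oxy]undeca-6,9-dienoate | COC(=O)C[C@@H](c1ccccc1)CC/C(O[Si](C)(C)C)=C/CC=C(C)C | intermediate
12 | lithium ester enolate of 11 | COC(O[Li])=C[C@@H](c1ccccc1)CC/C(O[Si](C)(C)C)=C/CC=C(C)C | intermediate
13 | tert-butyl{[(3S,6Z)-1-methoxy-10-methyl-3-phenyl-6-[(trimethylsilyl)oxy]undeca-1,6,9-trien-1-yl]oxy}dimethylsilane (C1=C2 geometry as formed) | COC(O[Si](C)(C)C(C)(C)C)=C[C@@H](c1ccccc1)CC/C(O[Si](C)(C)C)=C/CC=C(C)C | intermediate
14 | methyl (6S)-2-(3-methylbut-2-en-1-yl)-3-oxo-6-phenylcyclohexane-1-carboxylate, mixture of C1/C2 epimers | COC(=O)C1C(CC=C(C)C)C(=O)CC[C@@H]1c1ccccc1 | intermediate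
15 | methyl (1R,2S,6S)-2-(3-methylbut-2-en-1-yl)-3-oxo-6-phenylcyclohexane-1-carboxylate (1,2-trans, 1,6-trans) | COC(=O)[C@H]1[C@H](CC=C(C)C)C(=O)CC[C@@H]1c1ccccc1 | intermediate
16 | potassium C3–C4 enolate of 15 | COC(=O)[C@H]1[C@H](CC=C(C)C)C(O[K])=CC[C@@H]1c1ccccc1 | intermediate
17 | methyl (1R,2S,6S)-2-(3-methylbut-2-en-1-yl)-6-phenyl-3-[(trifluoromethanesulfonyl)oxy]cyclohex-3-ene-1-carboxylate | COC(=O)[C@H]1[C@H](CC=C(C)C)C(OS(=O)(=O)C(F)(F)F)=CC[C@@H]1c1ccccc1 | intermediate
18 | methyl (1S,2S,6S)-3-methyl-2-(3-methylbut-2-en-1-yl)-6-phenylcyclohex-3-ene-1-carboxylate | COC(=O)[C@H]1[C@H](CC=C(C)C)C(C)=CC[C@@H]1c1ccccc1 | intermediate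
19 | [(1S,2S,6S)-3-methyl-2-(3-methylbut-2-en-1-yl)-6-phenylcyclohex-3-en-1-yl]methanol | OC[C@H]1[C@H](CC=C(C)C)C(C)=CC[C@@H]1c1ccccc1 | intermediate
20 | (1S,2S,6S)-3-methyl-2-(3-methylbut-2-en-1-yl)-6-phenylcyclohex-3-ene-1-carbaldehyde | O=C[C@H]1[C@H](CC=C(C)C)C(C)=CC[C@@H]1c1ccccc1 | intermediate
21 | 3-hydroxy-4,5-dimethoxybenzaldehyde | O=Cc1cc(O)c(OC)c(OC)c1 | starting material
22 | 3,4-dimethoxy-5-(methoxymethoxy)benzaldehyde | O=Cc1cc(OCOC)c(OC)c(OC)c1 | intermediate
23 | 3,4-dimethoxy-5-(methoxymethoxy)phenyl formate | O=COc1cc(OCOC)c(OC)c(OC)c1 | intermediate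
24 | 3,4-dimethoxy-5-(methoxymethoxy)phenol | Oc1cc(OCOC)c(OC)c(OC)c1 | intermediate
25 | 1,2-dimethoxy-3,5-bis(methoxymethoxy)benzene | COCOc1cc(OCOC)c(OC)c(OC)c1 | intermediate
26 | [3,4-dimethoxy-2,6-bis(methoxymethoxy)phenyl]lithium | [Li]c1c(OCOC)cc(OC)c(OC)c1OCOC | intermediate
27 | [3,4-dimethoxy-2,6-bis(methoxymethoxy)phenyl][(1S,2S,6S)-3-methyl-2-(3-methylbut-2-en-1-yl)-6-phenylcyclohex-3-en-1-yl]methanol (carbinol epimers) | COCOc1cc(OC)c(OC)c(OCOC)c1C(O)[C@H]1[C@H](CC=C(C)C)C(C)=CC[C@@H]1c1ccccc1 | intermediate
28 | [3,4-dimethoxy-2,6-bis(methoxymethoxy)phenyl][(1S,2S,6S)-3-methyl-2-(3-methylbut-2-en-1-yl)-6-phenylcyclohex-3-en-1-yl]methanone | COCOc1cc(OC)c(OC)c(OCOC)c1C(=O)[C@H]1[C@H](CC=C(C)C)C(C)=CC[C@@H]1c1ccccc1 | intermediate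
29 | (2,6-dihydroxy-3,4-dimethoxyphenyl)[(1S,2S,6S)-3-methyl-2-(3-methylbut-2-en-1-yl)-6-phenylcyclohex-3-en-1-yl]methanone | COc1cc(O)c(C(=O)[C@H]2[C@H](CC=C(C)C)C(C)=CC[C@@H]2c2ccccc2)c(O)c1OC | target

**Step count and risks**

Total step count: 17 (steps 12–14 build the arene fragment).
Longest linear sequence: 14 steps (steps 1–11 and 15–17).

Steps most likely to fail:

1. Step 7 (proposed new method). The ketene silyl acetal may be solvolysed by methanol before it reaches the anode, its radical cation may be captured by methanol instead of closing the ring, or intermolecular coupling may compete. The fallback sets out from 11 and comes back to the route at 15 (through 14). It replaces the oxidative union by a polar one in which the ester alpha-carbon is the electrophile, using known chemistry throughout.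
 - The lithium enolate of 11 (LiN(i-Pr)2, THF, −78 °C) is sulfenylated with PhSSPh to methyl (3R,6Z)-10-methyl-3-phenyl-2-(phenylsulfanyl)-6-[(trimethylsilyl)oxy]undeca-6,9-dienoate F1 (C3 unchanged in space; the descriptor changes because of the sulfur substituent).
 - N-Chlorosuccinimide (CH2Cl2, 0 °C) chlorinates the sulfide alpha-position, which should react faster than the silyl enol ether, to methyl (3R,6Z)-2-chloro-10-methyl-3-phenyl-2-(phenylsulfanyl)-6-[(trimethylsilyl)oxy]undeca-6,9-dienoate F2.
 - ZnBr2 (catalytic, CH2Cl2, −20 °C → rt) ionises the chloro sulfide to a thionium ion that alkylates the silyl enol ether at C2 (alpha-chloro sulfide alkylation of silyl enol ethers). This closes the same C1–C2 bond and gives methyl (6R)-2-(3-methylbut-2-en-1-yl)-3-oxo-6-phenyl-1-(phenylsulfanyl)cyclohexane-1-carboxylate F3.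
 - Bu3SnH with AIBN (toluene, 80 °C) removes the sulfur to give 14, and NaOMe in MeOH equilibrates it to 15.

2. Step 15. The aryllithium may deprotonate the hindered alpha-branched aldehyde (enolisation, with epimerised aldehyde returned on quench) instead of adding to it, or the doubly ortho-substituted nucleophile may add too slowly. The fallback sets out from 18 and from aryllithium 26 and comes back at 28; it makes the ketone by acylation of a non-basic organometallic, so steps 10, 11 and 16 fall away.
 - Ester 18 is saponified (LiOH, THF–MeOH–H2O, 60 °C) to (1S,2S,6S)-3-methyl-2-(3-methylbut-2-en-1-yl)-6-phenylcyclohex-3-ene-1-carboxylic acid F4.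
 - (COCl)2 with catalytic DMF (CH2Cl2, 0 °C) converts it into (1S,2S,6S)-3-methyl-2-(3-methylbut-2-en-1-yl)-6-phenylcyclohex-3-ene-1-carbonyl chloride F5.
 - Aryllithium 26 is transmetalated with ZnCl2 (THF, −78 °C → rt) to chlorido[3,4-dimethoxy-2,6-bis(methoxymethoxy)phenyl]zinc F6.
 - Negishi acylation of F6 with F5 (Pd(PPh3)4, THF, rt → 50 °C) gives 28 directly.

3. Step 9. The Grignard reagent may add to the ester, or the hindered C3 triflate may be reduced or homocoupled under the iron catalysis. The fallback sets out from 17 and comes back at 18. It leaves the Grignard manifold for a Stille coupling with SnMe4 (Pd(PPh3)4, LiCl, THF, reflux), in which the neutral methyl donor cannot attack the ester. It makes no compound outside the list (F0).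

**Further compounds**
F1 | step 7 | methyl (3R,6Z)-10-methyl-3-phenyl-2-(phenylsulfanyl)-6-[(trimethylsilyl)oxy]undeca-6,9-dienoate (C2 epimers) | COC(=O)C(Sc1ccccc1)[C@@H](c1ccccc1)CC/C(O[Si](C)(C)C)=C/CC=C(C)C
F2 | step 7 | methyl (3R,6Z)-2-chloro-10-methyl-3-phenyl-2-(phenylsulfanyl)-6-[(trimethylsilyl)oxy]undeca-6,9-dienoate (C2 epimers) | COC(=O)C(Cl)(Sc1ccccc1)[C@@H](c1ccccc1)CC/C(O[Si](C)(C)C)=C/CC=C(C)C
F3 | step 7 | methyl (6R)-2-(3-methylbut-2-en-1-yl)-3-oxo-6-phenyl-1-(phenylsulfanyl)cyclohexane-1-carboxylate (C1/C2 epimers) | COC(=O)C1(Sc2ccccc2)C(CC=C(C)C)C(=O)CC[C@@H]1c1ccccc1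
F4 | step 15 | (1S,2S,6S)-3-methyl-2-(3-methylbut-2-en-1-yl)-6-phenylcyclohex-3-ene-1-carboxylic acid | OC(=O)[C@H]1[C@H](CC=C(C)C)C(C)=CC[C@@H]1c1ccccc1
F5 | step 15 | (1S,2S,6S)-3-methyl-2-(3-methylbut-2-en-1-yl)-6-phenylcyclohex-3-ene-1-carbonyl chloride | O=C(Cl)[C@H]1[C@H](CC=C(C)C)C(C)=CC[C@@H]1c1ccccc1
F6 | step 15 | chlorido[3,4-dimethoxy-2,6-bis(methoxymethoxy)phenyl]zinc | Cl[Zn]c1c(OCOC)cc(OC)c(OC)c1OCOC
F0 | step 9 | none | none
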